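**Opening runs.** The south-west, south and east runs differ in racemization catalyst, and at 25.0 min the readings of their excess of left-handed product rise with it: 29.0%, 29.8%, 34.3%.

| setting | south-west | south | east | maple | cedar |
|---|---|---|---|---|---|
| left-handed substrate | 0.050 M | 0.050 M | 0.050 M | 0.050 M | 0.050 M |
| right-handed substrate | 0.050 M | 0.050 M | 0.050 M | 0.050 M | 0.050 M |
| coupling partner | 0.20 M | 0.20 M | 0.20 M | 0.200 M | 0.200 M |
| free catalyst | 0.50 mM | 0.50 mM | 0.50 mM | 0.50 mM | 0.50 mM |
| racemization catalyst | 2.3 mM | 4 mM | 6.7 mM | 7.5 mM | 2.5 mM |
| impurity | 0.15 mM | 0.15 mM | 0.15 mM | 0.15 mM | 0.15 mM |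
| remark | run made earlier | run made earlier | run made earlier |  |  |
| time |  |  |  | 50 min | 50 min |

| run | time / min | left-handed product / % | right-handed product / % |
|---|---|---|---|
| south-west | 2.00 | 7.2 | 3.0 |
| south-west | 6.00 | 19.4 | 8.0 |
| south-west | 12.0 | 31.0 | 15.3 |
| south-west | 20.0 | 41.8 | 20.4 |
| south-west | 25.0 | 44.5 | 24.5 |
| south | 2.00 | 6.4 | 3.8 |
| south | 4.00 | 15.0 | 6.8 |
| south | 8.00 | 23.3 | 12.4 |
| south | 12.0 | 31.0 | 14.5 |
| south | 25.0 | 45.5 | 24.6 |
| east | 2.00 | 6.0 | 3.8 |
| east | 4.00 | 14.0 | 7.0 |
| east | 8.00 | 21.8 | 14.0 |
| east | 12.0 | 29.9 | 17.7 |
| east | 25.0 | 45.4 | 22.2 |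

(readings scatter by 1 percentage point)

- free catalyst is single-handed; left-handed substrate and right-handed substrate are mirror images of each other, charged as a racemate, each of them at the stated concentration
- an excess is the difference of the two amounts in percent of their sum
- an excess is below zero if the other one leads

1. which of the two ends with the higher excess of left-handed product over right-handed product in the product ("neither" if they lie within 2 percentage points) (maple / cedar / neither)
2. excess of left-handed product over right-handed product in the product at the end, maple
3. excess of left-handed product over right-handed product in the product at the end, cedar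

**Two times.** The first two readings of each run, at a mean of 3.33 min, average 11.3% left-handed and 5.40% right-handed product. Each hand is half the charge, so first-order loss gives k_L = 0.0771 /min and k_R = 0.0343 /min, a selectivity factor of 2.25. The coupling time is τ_c = 1/k_L = 13.0 min. The other time is τ_r, the racemization time, taken as inverse to the racemization catalyst charge c. Their ratio is ρ = τ_c/τ_r.

**The reckoning.** Substrate held racemic gives a reckoned ceiling of 38.4%. Without racemization, the two decays give a reckoned floor of 19.5% at 25.0 min and 8.84% at 50 min. Assume the excess stands the share ρ/(1+ρ) of the way from floor to ceiling. The three runs then give ρ = c/c*, with the equal-times charge c* = 2.25 mM. Keeping that share at 50 min, this reckoning gives maple 31.6% and cedar 24.4%.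

**The forecast.** It gives maple 26% and cedar 19%: “Maple should end higher, but not by much.” Both values lie below this reckoning.

**The flask.** Of the two, maple ends higher, with maple at 31.8% and cedar at 24.9%.

    racemization catalyst → spent catalyst A (k = 9.12 × 10⁻⁴ /s)
    coupling partner + free catalyst + right-handed substrate → free catalyst + right-handed product (k = 9.31 /M²/s)
    coupling partner + free catalyst + left-handed substrate → free catalyst + left-handed product (k = 20.8 /M²/s)
    left-handed substrate + racemization catalyst ⇌ right-handed substrate + racemization catalyst, rate k4*[racemization catalyst]*[left-handed substrate] forward; the back reaction follows from the equilibrium constant (k = 0.529 /M/s)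
    free catalyst + impurity → spent catalyst B (k = 1470 /M/s)
    coupling partner → decomposition product (k = 4.98 × 10⁻⁶ /s)

**A neighbour.** Maple had ρ = 3.34 and cedar 1.11. A neighbour of cedar, charged with 6.30 mM of racemization catalyst, has ρ = 2.80, and the same share gives 30.7%. That neighbour ends at 30.9%.

(Readings and results are calculated with constants of no real substance, noise included.)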